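## Retrosynthetic overview

1. Numbering (target): ring C1 (CHOAc), C2, C3, C4 (epoxide C–CH3), C5 (epoxide CH), C6 (lactone CH–O), C7, C8 (CHO‑tigloyl), C9, C10 (CH–CH3); butenolide C7=C11(C13H2OAc)–C12(=O)–O–C6.
2. Feature used: the ten‑membered carbocycle has a cis C4–C5 unit (the epoxide comes from a Z C4=C5 alkene) and oxygen on C8. A transannular C4–C8 bond therefore turns it into a cis‑bicyclo[5.3.0]decane (cyclopentane C4–C5–C6–C7–C8, cycloheptane C8–C9–C10–C1–C2–C3–C4) with a C8 alkoxide and a C5 sulfonate placed for C4–C8 heterolysis.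
3. Disconnections, last to first: acetates; butenolide by intramolecular Horner–Wadsworth–Emmons olefination of a C6‑O‑phosphonoacyl C7 ketone (C11–C13 from a phosphonoacetate); C6–OH‑directed epoxidation; C8 tiglate; Grob fragmentation of mesylate 25 to cyclodecenone 26.
4. Bicycle 25: C5/C6/C7 oxygenation through a C5 enone; C8–C9 bond by SmI2 Barbier closure; C4 configuration by CBS desymmetrisation of the 1,3‑dione; C1/C10 by catalytic anti‑crotylation of the acrolein Michael adduct of 2‑methylcyclopentane‑1,3‑dione.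
5. Ring order: cyclopentane (starting material) → cycloheptane (step 9) → cyclodecane (step 20) → epoxide (step 27) → butenolide (step 31).

Key step: step 20

Assumption (chemistry): stereocentres that are created and destroyed again (ozonide carbon of 9, acetal carbon of 20, phosphonate α‑carbon of 40–42) are expected as mixtures and are left unspecified in the SMILES; atom labels C1–C13 are those of line 1 throughout.

## Route

Step 1
Reactants: 1 2‑methylcyclopentane‑1,3‑dione; 2 acrolein
Product: 3 3‑(1‑methyl‑2,5‑dioxocyclopentyl)propanal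
Conditions: H2O, rt
Reagents that add atoms: none
Why: Michael addition of the acidic C–H of the cyclic 1,3‑dione to acrolein joins C4 (with its methyl and the future C5–C8) to C3–C2–C1 and creates no stereocentre.

Step 2
Reactants: 3 3‑(1‑methyl‑2,5‑dioxocyclopentyl)propanal; 4 (E)‑crotylboronic acid pinacol ester
Product: 5 2‑[(3S,4R)‑3‑hydroxy‑4‑methylhex‑5‑en‑1‑yl]‑2‑methylcyclopentane‑1,3‑dione (anti homoallylic alcohol)
Conditions: (R)‑TRIP [(R)‑3,3'‑bis(2,4,6‑triisopropylphenyl)‑1,1'‑binaphthyl‑2,2'‑diyl hydrogen phosphate] (5 mol %), 4 Å MS, toluene, −30 °C; aq. NaHCO3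
Reagents that add atoms: none
Why: Chiral phosphoric acid‑catalysed crotylboration through a closed chair transition state, in which the E‑crotyl geometry gives the anti C1–OH/C10–CH3 pair and the (R)‑acid is expected to direct addition to the Re face of the aldehyde (C1 S, C10 R), while the ketones are inert to the boronate.

Step 3
Reactants: 5 anti homoallylic alcohol
Product: 6 2‑[(3S,4R)‑3‑(tert‑butyldimethylsilyloxy)‑4‑methylhex‑5‑en‑1‑yl]‑2‑methylcyclopentane‑1,3‑dione
Conditions: TBSCl, imidazole, DMF, rt
Reagents that add atoms: tert‑butyldimethylsilyl chloride, CC(C)(C)[Si](C)(C)Cl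
Why: Standard silylation of the secondary C1 hydroxyl under non‑nucleophilic conditions that the base‑sensitive 2,2‑disubstituted dione tolerates.

Step 4
Reactants: 6 TBS ether dione
Product: 7 (2R,3R)‑2‑[(3S,4R)‑3‑(tert‑butyldimethylsilyloxy)‑4‑methylhex‑5‑en‑1‑yl]‑3‑hydroxy‑2‑methylcyclopentan‑1‑one (C5–OH cis to the side chain, trans to C4–CH3)
Conditions: (S)‑2‑methyl‑CBS‑oxazaborolidine (20 mol %), catecholborane, toluene, −78 → −40 °C
Reagents that add atoms: none
Why: Corey–Bakshi–Shibata reduction that desymmetrises the dione: the catalyst fixes the carbinol C5 as R (quaternary C4 as the large group) and hydride enters anti to the long C4 side chain, so that C4 becomes R; the minor diastereomer from the other carbonyl is removed by chromatography, and catecholborane leaves the vinyl group untouched at this temperature.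

Step 5
Reactants: 7 hydroxy ketone
Product: 8 (2R,3R)‑2‑[(3S,4R)‑3‑(tert‑butyldimethylsilyloxy)‑4‑methylhex‑5‑en‑1‑yl]‑2‑methyl‑3‑(triethylsilyloxy)cyclopentan‑1‑one
Conditions: TESCl, imidazole, CH2Cl2, 0 °C → rt
Reagents that add atoms: chlorotriethylsilane, CC[Si](Cl)(CC)CC
Why: Silylation masks the C5 hydroxyl, which would otherwise quench the organosamarium species of step 9, with a group that can later be removed beside the TBS ether.

Step 6
Reactants: 8 TES ether
Product: 10 (2S,3S)‑3‑(tert‑butyldimethylsilyloxy)‑2‑methyl‑5‑[(1R,2R)‑1‑methyl‑5‑oxo‑2‑(triethylsilyloxy)cyclopentyl]pentanal (C9 aldehyde), via secondary ozonide 9 (not isolated)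
Conditions: O3, CH2Cl2, −78 °C; then PPh3, −78 °C → rt
Reagents that add atoms: ozone, [O-][O+]=O
Why: Ozonolysis with reductive work‑up removes the terminal carbon of the vinyl group and leaves C9 as the aldehyde, the silyl ethers and the ketone being inert.

Step 7
Reactants: 10 C9 aldehyde
Product: 11 primary alcohol (C9–OH) of the same skeleton
Conditions: NaBH4, MeOH/CH2Cl2, −78 °C
Reagents that add atoms: none
Why: Borohydride reduction at low temperature is selective for the aldehyde over the hindered α‑quaternary cyclopentanone and leaves no time for epimerisation at C10.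

Step 8
Reactants: 11 primary alcohol
Product: 12 primary iodide (C9–I)
Conditions: I2, PPh3, imidazole, CH2Cl2, 0 °C → rt
Reagents that add atoms: iodine, II
Why: Appel‑type iodination of the primary alcohol under neutral conditions gives the radical/organometal precursor for ring closure.

Step 9
Reactants: 12 primary iodide
Product: 13 cis‑fused bicyclo[5.3.0]decane: C8 tertiary alcohol cis to C4–CH3, C5–OTES trans to C4–CH3, C1–OTBS, C10–CH3
Conditions: SmI2 (2.5 equiv), NiI2 (cat.), THF, 0 °C → rt
Reagents that add atoms: none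
Why: Intramolecular samarium Barbier reaction closes the seven‑membered ring by forming C8–C9; the tether on C4 can reach only the carbonyl face on its own side, so the fusion is cis (C8–OH cis to the angular methyl) and C8 follows from C4.

Step 10
Reactants: 13 bicyclic TES ether
Product: 14 diol (C5–OH, C8–OH; C1–OTBS kept)
Conditions: camphorsulfonic acid (cat.), MeOH/CH2Cl2, 0 °C
Reagents that add atoms: none
Why: Acid methanolysis removes the triethylsilyl group much faster than the hindered secondary TBS ether, freeing C5 so that it can serve as the ketone handle for oxygenating C6 and C7.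

Step 11
Reactants: 14 diol
Product: 16 enone (C5 ketone, C6=C7, tertiary C8–OH), via hydroxy ketone 15 (not isolated)
Conditions: IBX (4 equiv), DMSO, 25 → 70 °C
Reagents that add atoms: none
Why: IBX oxidises the secondary alcohol and then dehydrogenates the ketone in the same pot; only C6 carries α‑hydrogens (C4 is quaternary), so the double bond can form only at C6=C7.

Step 12
Reactants: 16 enone
Product: 17 allylic diol (C5–OH trans to C8–OH and to C4–CH3; C6=C7)
Conditions: Me4NBH(OAc)3, MeCN/AcOH, −30 °C
Reagents that add atoms: none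
Why: Evans–Saksena reduction: the acetoxyborohydride bound to the C8 hydroxyl (β to the carbonyl through C4) delivers hydride intramolecularly to the C5 carbonyl from the face of the angular groups, which gives the 1,3‑anti diol with C5–O trans to the angular methyl, as the fragmentation requires.

Step 13
Reactants: 17 allylic diol
Product: 18 C5 triethylsilyl ether (C8–OH free)
Conditions: TESCl, imidazole, DMF, 0 °C
Reagents that add atoms: chlorotriethylsilane, CC[Si](Cl)(CC)CC
Why: Chlorosilane/imidazole silylates the secondary hydroxyl only and leaves the tertiary C8 hydroxyl, which is needed as a directing group in steps 14 and 16.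

Step 14
Reactants: 18 allylic silyl ether
Product: 19 triol (C6–OH and C7–OH cis to C8–OH and to C4–CH3, trans to C5–OTES)
Conditions: OsO4 (5 mol %), Me3NO·2H2O, CH2Cl2, rt; aq. Na2SO3
Reagents that add atoms: osmium tetroxide (catalytic oxygen carrier), O=[Os](=O)(=O)=O; trimethylamine N‑oxide, C[N+](C)(C)[O-]; water, O
Why: Catalytic syn‑dihydroxylation in a non‑coordinating solvent, guided to the face of the hydrogen‑bonding tertiary C8 hydroxyl and away from the bulky C5 silyl ether and the cycloheptane methylenes, sets C6 (and the transient C7 centre).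

Step 15
Reactants: 19 triol
Product: 20 p‑methoxybenzylidene acetal across O6 and O7 (C8–OH free)
Conditions: 4‑MeOC6H4CH(OMe)2, PPTS (cat.), CH2Cl2, rt
Reagents that add atoms: 4‑methoxybenzaldehyde dimethyl acetal, COc1ccc(C(OC)OC)cc1
Why: Acid‑catalysed transacetalisation engages the two secondary cis hydroxyls as a dioxolane, the crowded tertiary ring‑fusion hydroxyl being far slower to react.

Step 16
Reactants: 20 acetal
Product: 21 C6 p‑methoxybenzyl ether with free C7–OH and C8–OH (C5–OTES, C1–OTBS)
Conditions: i‑Bu2AlH (4 equiv), CH2Cl2, −78 → 0 °C; aq. Rochelle salt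
Reagents that add atoms: none
Why: Hydroxyl‑directed reductive opening of the benzylidene acetal: the aluminium alkoxide formed at the cis C8 hydroxyl coordinates the neighbouring O7, that C–O bond is cleaved, and the p‑methoxybenzyl group stays on O6.

Step 17
Reactants: 21 PMB ether diol
Product: 22 C7 ketone (α‑hydroxy ketone with the tertiary C8–OH)
Conditions: Dess–Martin periodinane, NaHCO3, CH2Cl2, 0 °C → rt
Reagents that add atoms: none
Why: Dess–Martin oxidation converts the only secondary hydroxyl into the ketone under buffered, non‑basic conditions that spare the silyl and PMB ethers.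

Step 18
Reactants: 22 C7 ketone
Product: 24 C7 dimethyl ketal with free C5–OH and C8–OH, via silyl ether ketal 23 (not isolated)
Conditions: Me3SiOMe, Me3SiOTf (cat.), CH2Cl2, −78 °C; then MeOH, 0 °C; Et3N
Reagents that add atoms: methoxytrimethylsilane, CO[Si](C)(C)C
Why: Silyl triflate‑catalysed ketalisation converts the hindered ketone at low temperature, and the triflic acid set free on adding methanol then cleaves the triethylsilyl ether selectively.

Step 19
Reactants: 24 ketal diol
Product: 25 hydroazulenol mesylate (C5–OMs trans to C4–CH3, C6–OPMB and C8–OH cis to C4–CH3, C7(OMe)2, C1–OTBS)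
Conditions: MsCl, Et3N, CH2Cl2, −20 °C; used without chromatography
Reagents that add atoms: methanesulfonyl chloride, CS(=O)(=O)Cl
Why: Sulfonylation through the sulfene reaches the neopentyl secondary C5 hydroxyl and cannot touch the tertiary C8 hydroxyl, giving the 1,3‑diol monosulfonate.

Step 20
Reactants: 25 hydroazulenol mesylate
Product: 26 (Z)‑cyclodecenone ketal (C8 ketone, C7(OMe)2, C6–OPMB (R), Z C4=C5, C1–OTBS (S), C10–CH3 (R))
Conditions: KOtBu (1.1 equiv), THF, 0 °C
Reagents that add atoms: none
Why: KOtBu deprotonates the tertiary C8 hydroxyl and the alkoxide lone pair pushes through C8–C4 into C4–C5 as the mesylate leaves, a concerted Grob fragmentation of a 1,3‑diol monosulfonate, the closest known class being fragmentations of bicyclic hydroxy sulfonates to medium‑ring alkenones. No ring is closed end to end: the ten‑membered ring already exists as the perimeter of the bicyclo[5.3.0]decane and is set free when the shared C4–C8 bond breaks, so the entropic and transannular penalties of a macrocyclisation do not arise. No stereocentre is formed; C4, C5 and C8 become trigonal and C1, C6 and C10 are untouched. The alkene geometry is dictated by the substrate: with the mesylate trans to the angular methyl and pseudo‑equatorial in the cyclopentane envelope, C5–O lies antiperiplanar to C4–C8 and C3, not the methyl, is gauche to C6, so C3 and C6 end up cis on the new double bond (Z). The step needs fragmentation to outrun internal displacement of the mesylate and needs the product to survive the base; the antiperiplanar alignment secures the first, and the hydrogen‑free C7 ketal lets the new C8 ketone enolise only toward C9, so the C6 ether cannot be lost by β‑elimination.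

Step 21
Reactants: 26 cyclodecenone ketal
Product: 27 (8S)‑alcohol
Conditions: (R)‑2‑methyl‑CBS‑oxazaborolidine (0.5 equiv), catecholborane, toluene, −40 °C
Reagents that add atoms: none
Why: Corey–Bakshi–Shibata reduction under reagent control, with the fully substituted ketal carbon C7 as the large and C9H2 as the small substituent, should give the 8S carbinol, and catecholborane at low temperature does not hydroborate the trisubstituted alkene.

Step 22
Reactants: 27 (8S)‑alcohol; 28 tiglic acid
Product: 30 C8 tiglate, via tigloyl trichlorobenzoyl anhydride 29 (not isolated)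
Conditions: 28, 2,4,6‑trichlorobenzoyl chloride, Et3N, THF, rt; then 27, DMAP, toluene, 60 °C
Reagents that add atoms: none
Why: Yamaguchi esterification acylates the hindered secondary hydroxyl, and the E‑configured tigloyl group is the thermodynamic isomer, so it is not at risk under DMAP.

Step 23
Reactants: 30 C8 tiglate
Product: 31 C1 alcohol
Conditions: Bu4NF, AcOH, THF, rt
Reagents that add atoms: none
Why: Buffered fluoride cleaves the C1 silyl ether while the ester, ketal and PMB ether persist; the C1 oxygen is exchanged now because a free C1 hydroxyl must not coexist with the later C7 ketone (transannular hemiketal) or the C4–C5 epoxide (tetrahydrofuran formation).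

Step 24
Reactants: 31 C1 alcohol
Product: 32 C1 acetate
Conditions: Ac2O, pyridine, DMAP (cat.), CH2Cl2, rt
Reagents that add atoms: acetic anhydride, CC(=O)OC(C)=O
Why: Routine acetylation installs the first acetate of the target at the only free hydroxyl.

Step 25
Reactants: 32 C1 acetate
Product: 33 C7 ketone (C6–OPMB, C8–O‑tigloyl, Z C4=C5)
Conditions: TsOH·H2O (cat.), acetone/H2O, 40 °C
Reagents that add atoms: water, O
Why: Acid‑catalysed ketal hydrolysis is carried out before the acid‑labile epoxide exists; it is helped by the relief of transannular strain on going to a trigonal ring carbon, and the β,γ‑alkene is not expected to move into conjugation because a planar enone is disfavoured in a ten‑membered ring.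

Step 26
Reactants: 33 C7 ketone
Product: 34 α‑hydroxy ketone (C6–OH, C7=O)
Conditions: DDQ, CH2Cl2/pH 7 buffer, 0 °C
Reagents that add atoms: none
Why: Oxidative cleavage of the p‑methoxybenzyl ether under neutral conditions frees the allylic C6 hydroxyl without disturbing the esters or the alkene.

Step 27
Reactants: 34 α‑hydroxy ketone
Product: 35 epoxy ketol (C4–C5 epoxide with its oxygen cis to C6–OH; C4 R, C5 S)
Conditions: VO(acac)2 (5 mol %), t‑BuOOH, CH2Cl2, 0 °C
Reagents that add atoms: tert‑butyl hydroperoxide, CC(C)(C)OO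
Why: Vanadium‑catalysed hydroxyl‑directed epoxidation delivers the peroxide oxygen to the alkene face next to the coordinated C6 hydroxyl, as with medium‑ring (Z)‑cycloalkenols, giving the cis epoxy alcohol with the C4/C5 configuration of the target; the electron‑poor tiglate alkene does not react.

Step 28
Reactants: 36 allyl diethylphosphonoacetate; 37 paraformaldehyde; 38 4‑methoxybenzyl alcohol
Product: 40 allyl 2‑(diethoxyphosphoryl)‑3‑[(4‑methoxybenzyl)oxy]propanoate (racemic), via phosphonoacrylate 39 (not isolated)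
Conditions: piperidine (cat.), 38 (excess), 80 °C
Reagents that add atoms: none
Why: Knoevenagel condensation with formaldehyde gives the 2‑phosphonoacrylate, which takes up the alcohol by oxa‑Michael addition, the same course the standard preparation follows in methanol.

Step 29
Reactants: 40 allyl ester
Product: 41 2‑(diethoxyphosphoryl)‑3‑[(4‑methoxybenzyl)oxy]propanoic acid (racemic)
Conditions: Pd(PPh3)4 (cat.), morpholine, THF, rt; aq. KHSO4
Reagents that add atoms: none
Why: Palladium‑catalysed allyl transfer to morpholine (Tsuji–Trost deallylation) liberates the acid under neutral conditions that cannot trigger retro‑Michael loss of the benzylic alkoxide.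

Step 30
Reactants: 35 epoxy ketol; 41 phosphonate acid
Product: 42 C6 ester of 35 with 41
Conditions: DCC, DMAP (cat.), CH2Cl2, 0 °C
Reagents that add atoms: none
Why: Steglich esterification acylates the only hydroxyl under conditions too weakly basic to enolise the α‑acyloxy ketone or open the epoxide.

Step 31
Reactants: 42 phosphonate ester
Product: 43 butenolide with C13–OPMB (C7=C11, lactone C12 to O6)
Conditions: LiCl, i‑Pr2NEt, MeCN, rt
Reagents that add atoms: none
Why: Intramolecular Horner–Wadsworth–Emmons olefination under Masamune–Roush conditions closes the five‑membered lactone onto the C7 ketone; a β‑alkoxy phosphonate carbanion can lose alkoxide only reversibly, so it is funnelled into the olefination, and the amine/LiCl base is too mild to epimerise C6 or C8 or to open the epoxide by β‑elimination.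

Step 32
Reactants: 43 C13 PMB ether
Product: 44 C13 alcohol
Conditions: DDQ, CH2Cl2/pH 7 buffer, rt
Reagents that add atoms: none
Why: Neutral oxidative removal of the p‑methoxybenzyl group spares the epoxide, the three ester‑type carbonyls and the acidic C6–H of the butenolide.

Step 33
Reactants: 44 C13 alcohol
Product: 45 CNP0287840.1 (target)
Conditions: Ac2O, pyridine, DMAP (cat.), CH2Cl2, 0 °C
Reagents that add atoms: acetic anhydride, CC(=O)OC(C)=O
Why: Acetylation of the primary allylic hydroxyl under mild conditions completes the target without touching any stereocentre.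

## Compound list

1 | 2‑methylcyclopentane‑1,3‑dione | CC1C(=O)CCC1=O | starting material
2 | acrolein | C=CC=O | starting material
3 | 3‑(1‑methyl‑2,5‑dioxocyclopentyl)propanal | CC1(CCC=O)C(=O)CCC1=O | intermediate
4 | (E)‑crotylboronic acid pinacol ester | C/C=C/CB1OC(C)(C)C(C)(C)O1 | starting material
5 | 2‑[(3S,4R)‑3‑hydroxy‑4‑methylhex‑5‑en‑1‑yl]‑2‑methylcyclopentane‑1,3‑dione | C=C[C@@H](C)[C@@H](O)CCC1(C)C(=O)CCC1=O | intermediate
6 | 2‑[(3S,4R)‑3‑(tert‑butyldimethylsilyloxy)‑4‑methylhex‑5‑en‑1‑yl]‑2‑methylcyclopentane‑1,3‑dione | C=C[C@@H](C)[C@@H](O[Si](C)(C)C(C)(C)C)CCC1(C)C(=O)CCC1=O | intermediate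
7 | (2R,3R)‑2‑[(3S,4R)‑3‑(tert‑butyldimethylsilyloxy)‑4‑methylhex‑5‑en‑1‑yl]‑3‑hydroxy‑2‑methylcyclopentan‑1‑one | C=C[C@@H](C)[C@@H](O[Si](C)(C)C(C)(C)C)CC[C@]1(C)[C@H](O)CCC1=O | intermediate
8 | triethylsilyl ether of 7 | C=C[C@@H](C)[C@@H](O[Si](C)(C)C(C)(C)C)CC[C@]1(C)[C@H](O[Si](CC)(CC)CC)CCC1=O | intermediate
9 | secondary ozonide of 8 (1,2,4‑trioxolane in place of the vinyl group) | O1COC(O1)[C@@H](C)[C@@H](O[Si](C)(C)C(C)(C)C)CC[C@]1(C)[C@H](O[Si](CC)(CC)CC)CCC1=O | intermediate
10 | (2S,3S)‑3‑(tert‑butyldimethylsilyloxy)‑2‑methyl‑5‑[(1R,2R)‑1‑methyl‑5‑oxo‑2‑(triethylsilyloxy)cyclopentyl]pentanal | O=C[C@@H](C)[C@@H](O[Si](C)(C)C(C)(C)C)CC[C@]1(C)[C@H](O[Si](CC)(CC)CC)CCC1=O | intermediate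
11 | primary alcohol from 10 (C9–OH) | OC[C@@H](C)[C@@H](O[Si](C)(C)C(C)(C)C)CC[C@]1(C)[C@H](O[Si](CC)(CC)CC)CCC1=O | intermediate
12 | primary iodide from 11 (C9–I) | IC[C@@H](C)[C@@H](O[Si](C)(C)C(C)(C)C)CC[C@]1(C)[C@H](O[Si](CC)(CC)CC)CCC1=O | intermediate
13 | cis‑fused bicyclo[5.3.0]decan‑8‑ol, C5–OTES, C1–OTBS, C4 and C10 methyls | O[C@@]12C[C@@H](C)[C@@H](O[Si](C)(C)C(C)(C)C)CC[C@]1(C)[C@H](O[Si](CC)(CC)CC)CC2 | intermediate
14 | C5,C8‑diol from 13 | O[C@@]12C[C@@H](C)[C@@H](O[Si](C)(C)C(C)(C)C)CC[C@]1(C)[C@H](O)CC2 | intermediate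
15 | β‑hydroxy ketone (C5 ketone, C8–OH) | O[C@@]12C[C@@H](C)[C@@H](O[Si](C)(C)C(C)(C)C)CC[C@]1(C)C(=O)CC2 | intermediate
16 | enone (C5 ketone, C6=C7, C8–OH) | O[C@@]12C[C@@H](C)[C@@H](O[Si](C)(C)C(C)(C)C)CC[C@]1(C)C(=O)C=C2 | intermediate
17 | allylic diol (C5–OH trans to C8–OH) | O[C@@]12C[C@@H](C)[C@@H](O[Si](C)(C)C(C)(C)C)CC[C@]1(C)[C@H](O)C=C2 | intermediate
18 | C5 triethylsilyl ether of 17 | O[C@@]12C[C@@H](C)[C@@H](O[Si](C)(C)C(C)(C)C)CC[C@]1(C)[C@H](O[Si](CC)(CC)CC)C=C2 | intermediate
19 | C6,C7,C8‑triol (all cis to C4–CH3), C5–OTES | O[C@@]12C[C@@H](C)[C@@H](O[Si](C)(C)C(C)(C)C)CC[C@]1(C)[C@H](O[Si](CC)(CC)CC)[C@@H](O)[C@H]2O | intermediate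
20 | O6,O7 p‑methoxybenzylidene acetal of 19 | O[C@@]12C[C@@H](C)[C@@H](O[Si](C)(C)C(C)(C)C)CC[C@]1(C)[C@H](O[Si](CC)(CC)CC)[C@@H](O3)[C@H]2OC3c4ccc(OC)cc4 | intermediate
21 | C6 PMB ether, C7–OH, C8–OH, C5–OTES | O[C@@]12C[C@@H](C)[C@@H](O[Si](C)(C)C(C)(C)C)CC[C@]1(C)[C@H](O[Si](CC)(CC)CC)[C@@H](OCc3ccc(OC)cc3)[C@H]2O | intermediate
22 | C7 ketone from 21 | O[C@@]12C[C@@H](C)[C@@H](O[Si](C)(C)C(C)(C)C)CC[C@]1(C)[C@H](O[Si](CC)(CC)CC)[C@@H](OCc3ccc(OC)cc3)C2=O | intermediate
23 | C7 dimethyl ketal, C5–OTES | O[C@@]12C[C@@H](C)[C@@H](O[Si](C)(C)C(C)(C)C)CC[C@]1(C)[C@H](O[Si](CC)(CC)CC)[C@@H](OCc3ccc(OC)cc3)C2(OC)OC | intermediate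
24 | C7 dimethyl ketal, C5–OH, C8–OH | O[C@@]12C[C@@H](C)[C@@H](O[Si](C)(C)C(C)(C)C)CC[C@]1(C)[C@H](O)[C@@H](OCc3ccc(OC)cc3)C2(OC)OC | intermediate
25 | hydroazulenol mesylate (fragmentation precursor) | O[C@@]12C[C@@H](C)[C@@H](O[Si](C)(C)C(C)(C)C)CC[C@]1(C)[C@H](OS(C)(=O)=O)[C@@H](OCc3ccc(OC)cc3)C2(OC)OC | intermediate
26 | (Z)‑cyclodecenone ketal (fragmentation product) | O=C1C[C@@H](C)[C@@H](O[Si](C)(C)C(C)(C)C)CC/C(C)=C\[C@@H](OCc2ccc(OC)cc2)C1(OC)OC | intermediate
27 | (8S)‑alcohol from 26 | O[C@H]1C[C@@H](C)[C@@H](O[Si](C)(C)C(C)(C)C)CC/C(C)=C\[C@@H](OCc2ccc(OC)cc2)C1(OC)OC | intermediate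
28 | tiglic acid, (E)‑2‑methylbut‑2‑enoic acid | C/C=C(\C)C(=O)O | starting material
29 | tiglic 2,4,6‑trichlorobenzoic anhydride | C/C=C(\C)C(=O)OC(=O)c1c(Cl)cc(Cl)cc1Cl | intermediate
30 | C8 tiglate, C1–OTBS | C/C=C(\C)C(=O)O[C@H]1C[C@@H](C)[C@@H](O[Si](C)(C)C(C)(C)C)CC/C(C)=C\[C@@H](OCc2ccc(OC)cc2)C1(OC)OC | intermediate
31 | C8 tiglate, C1–OH | C/C=C(\C)C(=O)O[C@H]1C[C@@H](C)[C@@H](O)CC/C(C)=C\[C@@H](OCc2ccc(OC)cc2)C1(OC)OC | intermediate
32 | C8 tiglate, C1 acetate, C7 ketal | C/C=C(\C)C(=O)O[C@H]1C[C@@H](C)[C@@H](OC(C)=O)CC/C(C)=C\[C@@H](OCc2ccc(OC)cc2)C1(OC)OC | intermediate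
33 | C7 ketone, C6–OPMB | C/C=C(\C)C(=O)O[C@H]1C[C@@H](C)[C@@H](OC(C)=O)CC/C(C)=C\[C@@H](OCc2ccc(OC)cc2)C1=O | intermediate
34 | α‑hydroxy ketone (C6–OH, C7=O) | C/C=C(\C)C(=O)O[C@H]1C[C@@H](C)[C@@H](OC(C)=O)CC/C(C)=C\[C@@H](O)C1=O | intermediate
35 | epoxy ketol (C4–C5 epoxide cis to C6–OH) | C/C=C(\C)C(=O)O[C@H]1C[C@@H](C)[C@@H](OC(C)=O)CC[C@@]2(C)O[C@H]2[C@@H](O)C1=O | intermediate
36 | allyl diethylphosphonoacetate | C=CCOC(=O)CP(=O)(OCC)OCC | starting material
37 | paraformaldehyde (as formaldehyde) | C=O | starting material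
38 | 4‑methoxybenzyl alcohol | COc1ccc(CO)cc1 | starting material
39 | allyl 2‑(diethoxyphosphoryl)acrylate | C=CCOC(=O)C(=C)P(=O)(OCC)OCC | intermediate
40 | allyl 2‑(diethoxyphosphoryl)‑3‑[(4‑methoxybenzyl)oxy]propanoate | C=CCOC(=O)C(COCc1ccc(OC)cc1)P(=O)(OCC)OCC | intermediate
41 | 2‑(diethoxyphosphoryl)‑3‑[(4‑methoxybenzyl)oxy]propanoic acid | OC(=O)C(COCc1ccc(OC)cc1)P(=O)(OCC)OCC | intermediate
42 | C6 ester of 35 with 41 | C/C=C(\C)C(=O)O[C@H]1C[C@@H](C)[C@@H](OC(C)=O)CC[C@@]2(C)O[C@H]2[C@@H](OC(=O)C(COCc3ccc(OC)cc3)P(=O)(OCC)OCC)C1=O | intermediate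
43 | butenolide with C13–OPMB | C/C=C(\C)C(=O)O[C@H]1C[C@@H](C)[C@@H](OC(C)=O)CC[C@@]2(C)O[C@H]2[C@H]2OC(=O)C(COCc3ccc(OC)cc3)=C12 | intermediate
44 | butenolide with C13–OH | C/C=C(\C)C(=O)O[C@H]1C[C@@H](C)[C@@H](OC(C)=O)CC[C@@]2(C)O[C@H]2[C@H]2OC(=O)C(CO)=C12 | intermediate
45 | CNP0287840.1 | C/C=C(\C)C(=O)O[C@H]1C[C@@H](C)[C@@H](OC(C)=O)CC[C@@]2(C)O[C@H]2[C@H]2OC(=O)C(COC(C)=O)=C12 | target

## Step count and risks

Total step count: 33 (31 in the main line, 2 for phosphonate acid 41). Longest linear sequence: 31 steps (1 → 45; steps 1–27 and 30–33).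

Steps most likely to fail:

**Step 20 (key fragmentation).** The C8 alkoxide may displace the mesylate internally instead of fragmenting, or the cyclopentane may not reach the envelope in which C5–O is anti to C4–C8, so that cleavage stalls and the base attacks elsewhere. The fallback sets out from diol 24 and returns at 26, with a carbonyl rather than a sulfonate as the electron sink. Dess–Martin oxidation of the C5 hydroxyl should give the β‑hydroxy ketone F1. Its potassium alkoxide (KN(SiMe3)2, THF, −78 °C) should cleave the same C4–C8 bond by retro‑aldol reaction, which the crowded, fully substituted aldol favours, and the ring‑opened C4=C5 enolate is trapped with PhNTf2 as the enol triflate F2, ring‑cis geometry being expected in a ten‑membered ring. Reduction of the triflate (Pd(OAc)2, PPh3, Bu3N, HCO2H, DMF) then gives 26.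

**Step 9 (Barbier closure).** Seven‑membered ring formation may be slower than reduction of the iodide to the alkane or of the ketone to the ketyl, so that open‑chain reduction products accumulate. The fallback sets out from aldehyde 10 and returns at 13. SmI2‑mediated ketone–aldehyde pinacol cyclisation (THF, t‑BuOH, −78 °C → rt) should give the cis‑fused C8,C9‑diol F3. The secondary C9 hydroxyl is converted into the O‑phenyl thionocarbonate F4 (PhOC(S)Cl, pyridine, CH2Cl2), and Barton–McCombie deoxygenation (Bu3SnH, AIBN, toluene, 80 °C) removes the C9 oxygen to give 13.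

**Step 27 (directed epoxidation of the α‑ketol).** The vanadium peroxide may oxidise the α‑hydroxy ketone, or the ketol may isomerise, before oxygen transfer to the alkene, and chelation by the ketone may erode facial delivery. The fallback sets out from 32 and returns at 35, with epoxidation before the ketone is unmasked. DDQ removal of the PMB group from 32 gives the hydroxy ketal F5, and VO(acac)2/t‑BuOOH epoxidation of this plain allylic alcohol gives the epoxy alcohol F6. Transketalisation (PPTS, wet acetone, rt) then releases the C7 ketone to give 35.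

## Further compounds

F1 | step 20 | β‑hydroxy ketone (C5 ketone, C8–OH, C6–OPMB, C7 dimethyl ketal) | O[C@@]12C[C@@H](C)[C@@H](O[Si](C)(C)C(C)(C)C)CC[C@]1(C)C(=O)[C@@H](OCc3ccc(OC)cc3)C2(OC)OC
F2 | step 20 | enol triflate (C4=C5–OTf, C8 ketone, ring‑cis) | O=C1C[C@@H](C)[C@@H](O[Si](C)(C)C(C)(C)C)CC/C(C)=C(/OS(=O)(=O)C(F)(F)F)[C@@H](OCc2ccc(OC)cc2)C1(OC)OC
F3 | step 9 | cis‑fused C8,C9‑diol (C9 configuration unspecified) | O[C@@]12C(O)[C@@H](C)[C@@H](O[Si](C)(C)C(C)(C)C)CC[C@]1(C)[C@H](O[Si](CC)(CC)CC)CC2
F4 | step 9 | O‑phenyl thionocarbonate of the C9 hydroxyl | O[C@@]12C(OC(=S)Oc3ccccc3)[C@@H](C)[C@@H](O[Si](C)(C)C(C)(C)C)CC[C@]1(C)[C@H](O[Si](CC)(CC)CC)CC2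
F5 | step 27 | hydroxy ketal (C6–OH, C7 dimethyl ketal, Z C4=C5) | C/C=C(\C)C(=O)O[C@H]1C[C@@H](C)[C@@H](OC(C)=O)CC/C(C)=C\[C@@H](O)C1(OC)OC
F6 | step 27 | epoxy alcohol (C4–C5 epoxide cis to C6–OH, C7 dimethyl ketal) | C/C=C(\C)C(=O)O[C@H]1C[C@@H](C)[C@@H](OC(C)=O)CC[C@@]2(C)O[C@H]2[C@@H](O)C1(OC)OC
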